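**Retrosynthetic overview**
1. Glabrescione B (8) ⇒ the γ-pyranone ring is closed last by forming the aryl C8a–O1 bond: the enolate oxygen of an α-formyl deoxybenzoin displaces one ortho-methoxy group of a 2,4,6-trimethoxyphenyl ketone (new step); C-2 comes from ethyl formate.
2. Bis-prenyl deoxybenzoin 5 ⇒ double O-prenylation of catechol ketone 3.
3. Ketone 3 ⇒ Friedel–Crafts acylation of threefold-symmetric 1,3,5-trimethoxybenzene (1) with 3,4-dihydroxyphenylacetic acid (2); only one regioisomer is possible.
4. Ring order: rings A and B are bought; the only ring formed is ring C (pyranone), in the final step.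

Assumption: the target has no stereocentre and no stereogenic double bond, so the "single enantiomer" is the one achiral structure given and no stereocontrol is needed.

**Step 1**
Reactants: 1 1,3,5-trimethoxybenzene; 2 3,4-dihydroxyphenylacetic acid
Product: 3 2-(3,4-dihydroxyphenyl)-1-(2,4,6-trimethoxyphenyl)ethan-1-one
Conditions: 1 (1.3 equiv), Eaton's reagent (P2O5/MeSO3H), rt → 40 °C, 3 h; ice-water
Reagents that add atoms: none
Why: Friedel–Crafts acylation: the activated acyl species from 2 is trapped by the very electron-rich, symmetric arene 1 (one regioisomer only), the ketone formed deactivates the ring against a second acylation, and free phenols are tolerated in this medium; no stereocentre is formed.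

**Step 2**
Reactants: 3 2-(3,4-dihydroxyphenyl)-1-(2,4,6-trimethoxyphenyl)ethan-1-one; 4 prenyl bromide (1-bromo-3-methylbut-2-ene)
Product: 5 2-{3,4-bis[(3-methylbut-2-en-1-yl)oxy]phenyl}-1-(2,4,6-trimethoxyphenyl)ethan-1-one
Conditions: 4 (2.3 equiv), K2CO3 (3 equiv), acetone, reflux, N2, 8 h
Reagents that add atoms: none
Why: Williamson ether synthesis: both catechol phenoxides are alkylated by the primary allylic bromide in SN2 fashion, while carbonate in acetone is too weak to enolise the hindered benzyl ketone to a useful extent; no stereocentre is formed.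

**Step 3**
Reactants: 5 2-{3,4-bis[(3-methylbut-2-en-1-yl)oxy]phenyl}-1-(2,4,6-trimethoxyphenyl)ethan-1-one; 6 ethyl formate
Product: 8 glabrescione B, via potassium hydroxymethylene-ketone enolate 7 (not isolated)
Conditions: 6 (5 equiv), t-BuOK (1.3 equiv), THF, 0 °C → rt, 2 h; then KHCO3 (1.5 equiv), 18-crown-6 (0.2 equiv), DMSO (THF and excess 6 distilled off), 90 °C, 12 h, N2
Reagents that add atoms: none
Why: Proposed new method: Claisen formylation of the benzylic ketone (known) gives enolate 7, a vinylogous carboxylate whose terminal oxygen sits over the face of the twisted, di-ortho-substituted trimethoxyphenyl ring; on heating in DMSO it adds to the ortho C–OMe carbon (Meisenheimer adduct stabilised by the C-4 carbonyl; the two remaining methoxy groups are meta to the site of attack and do not deactivate it), methoxide leaves and the aromatic pyranone forms, while KHCO3 turns the excess alkoxide and the released methoxide into carbonate-level base so that the prenyl ethers escape alkoxide/DMSO 1,4-elimination and the chromone is not opened at C-2; the closest known reaction type is the base-mediated cyclisation of 2-hydroxy-2'-methoxybenzophenones to xanthones by intramolecular SNAr loss of methoxide (and SNAr chromone closures of 2-fluoroaryl 1,3-dicarbonyls), not shown for a formyl-ketone enolate closing an isoflavone on a methoxy leaving group; no stereocentre is formed.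

**Compound list**
1 | 1,3,5-trimethoxybenzene | COc1cc(OC)cc(OC)c1 | starting material
2 | 3,4-dihydroxyphenylacetic acid | OC(=O)Cc1ccc(O)c(O)c1 | starting material
3 | 2-(3,4-dihydroxyphenyl)-1-(2,4,6-trimethoxyphenyl)ethan-1-one | COc1cc(OC)c(C(=O)Cc2ccc(O)c(O)c2)c(OC)c1 | intermediate
4 | prenyl bromide (1-bromo-3-methylbut-2-ene) | CC(C)=CCBr | starting material
5 | 2-{3,4-bis[(3-methylbut-2-en-1-yl)oxy]phenyl}-1-(2,4,6-trimethoxyphenyl)ethan-1-one | COc1cc(OC)c(C(=O)Cc2ccc(OCC=C(C)C)c(OCC=C(C)C)c2)c(OC)c1 | intermediate
6 | ethyl formate | CCOC=O | starting material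
7 | potassium (Z)-2-{3,4-bis[(3-methylbut-2-en-1-yl)oxy]phenyl}-3-oxo-3-(2,4,6-trimethoxyphenyl)prop-1-en-1-olate | [K+].[O-]/C=C(/c1ccc(OCC=C(C)C)c(OCC=C(C)C)c1)C(=O)c1c(OC)cc(OC)cc1OC | intermediate (not isolated)
8 | glabrescione B, 3-{3,4-bis[(3-methylbut-2-en-1-yl)oxy]phenyl}-5,7-dimethoxy-4H-chromen-4-one | COc1cc(OC)c2c(=O)c(-c3ccc(OCC=C(C)C)c(OCC=C(C)C)c3)coc2c1 | target

**Step count and risk**
Total steps: 3. Longest linear sequence: 3 (1 + 2 → 3 → 5 → 8).

Step 3 (the new step) is the most likely to fail: the enolate oxygen may be too weak a nucleophile for methoxide displacement, or the prenyl ethers may suffer under the conditions. The fallback uses known chemistry only; it sets out from 3 and comes back to the route at 8. BCl3 (CH2Cl2, −78 → 0 °C, excess to allow for catechol borate formation) removes one ortho-methyl group under chelation control to give 2-(3,4-dihydroxyphenyl)-1-(2-hydroxy-4,6-dimethoxyphenyl)ethan-1-one F3. The standard deoxybenzoin ring closure with DMF/BF3·OEt2/MeSO2Cl (C-2 from DMF, ring closed by the free phenol) then gives 3-(3,4-dihydroxyphenyl)-5,7-dimethoxy-4H-chromen-4-one F4. Alkylation of F4 with 4 and K2CO3 in acetone gives 8.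

Step 1 may give aryl esters, oligomers or self-acylation because the acid carries a free catechol. The fallback makes the C(α)–aryl bond instead of the C(acyl)–aryl bond and runs under base only; it sets out from 1 and 4 and comes back at 5, skipping 3. Compound 1 is acetylated (Ac2O, cat. Bi(OTf)3) to 1-(2,4,6-trimethoxyphenyl)ethan-1-one F1, which can also be bought. Commercial 4-bromocatechol (Oc1ccc(Br)cc1O) is alkylated with 4 and K2CO3 to 4-bromo-1,2-bis[(3-methylbut-2-en-1-yl)oxy]benzene F2. Pd-catalysed ketone α-arylation of F1 with F2 (Pd2(dba)3/Xantphos, NaOt-Bu, toluene, 80 °C) gives 5.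

Step 2 may suffer from C-alkylation at the benzylic ketone position or incomplete double alkylation. The fallback sets out from 3 and comes back at 5: Mitsunobu etherification with 3-methylbut-2-en-1-ol (CC(C)=CCO), PPh3 and DIAD in THF at 0 °C → rt, which involves no enolate. No new compound is made on the way (F0).

**Further compounds**
F1 | step 1 | 1-(2,4,6-trimethoxyphenyl)ethan-1-one | COc1cc(OC)c(C(C)=O)c(OC)c1
F2 | step 1 | 4-bromo-1,2-bis[(3-methylbut-2-en-1-yl)oxy]benzene | CC(C)=CCOc1ccc(Br)cc1OCC=C(C)C
F0 | step 2 | none | none
F3 | step 3 | 2-(3,4-dihydroxyphenyl)-1-(2-hydroxy-4,6-dimethoxyphenyl)ethan-1-one | COc1cc(O)c(C(=O)Cc2ccc(O)c(O)c2)c(OC)c1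
F4 | step 3 | 3-(3,4-dihydroxyphenyl)-5,7-dimethoxy-4H-chromen-4-one | COc1cc(OC)c2c(=O)c(-c3ccc(O)c(O)c3)coc2c1
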